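The leftover that judges the next run is the double product standing in the flask at the end, and the decision is whether larch's extra reagent over ash buys any of it.

| setting | Friday's | Sunday's | larch | ash |
|---|---|---|---|---|
| solid substrate | 0.25 M | 0.25 M | 0.25 M | 0.25 M |
| reagent | 0.33 M | 0.34 M | 0.375 M | 0.300 M |
| remark | run made earlier | run made earlier |  |  |
| time |  |  | 25 min | 25 min |

| run | time / min | double product / % | first product / % |
|---|---|---|---|
| Friday's | 1.50 | 0.4 | 2.3 |
| Friday's | 4.00 | 2.1 | 4.5 |
| Friday's | 8.00 | 3.0 | 7.5 |
| Friday's | 12.0 | 3.8 | 9.4 |
| Friday's | 20.0 | 5.7 | 11.3 |
| Sunday's | 1.50 | 0.8 | 2.2 |
| Sunday's | 4.00 | 2.0 | 4.7 |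
| Sunday's | 8.00 | 2.4 | 7.3 |
| Sunday's | 12.0 | 3.6 | 8.0 |
| Sunday's | 20.0 | 4.4 | 10.9 |

(each reading ± 0.5 percentage points)

1. which of these holds the largest part of the solid substrate at the end of larch (tetra adduct / double product / solid substrate / first product / triple product)
2. which of these holds the largest part of the solid substrate at the end of ash (tetra adduct / double product / solid substrate / first product / triple product)
3. amount of double product at the end of ash, in percent of the solid substrate charged

- solid substrate is a solid; its amount is given per volume of the solution
- the analysis behind the earlier runs scatters by 0.5 percentage points, standard deviation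
- steps thought possible: starting material + reagent -> first product; reagent + first product -> double product; reagent + double product -> triple product; reagent + triple product <-> tetra adduct; solid substrate <-> starting material
- at the start none of the solid substrate is in solution

1. Picture tanks in series: first product drains into double product, and double product drains into triple product. Each drain takes one reagent, so at the c(reagent) of the moment each is pseudo-first-order, with a time constant inverse to that c(reagent). A tank that follows its feed then holds c(double product)/c(first product) equal to the ratio of the two time constants, and c(reagent) cancels.

2. Summed over Friday's and Sunday's runs, double product over first product reads 0.425 at 12.0 min and 0.455 at 20.0 min; this last reading is the relay ratio. The runs charged 0.33 M and 0.34 M, too close to test the cancelling, so that part is reckoned, not read.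

3. First product averages 8.70% at 12.0 min and 11.1% at 20.0 min. Drawn straight on to 25 min, it reaches 12.6%. Taking that for both flasks, the relay ratio gives 5.73% of double product in larch and in ash alike. So this reckoning keeps ash's 0.300 M of reagent rather than larch's 0.375 M.

4. The forecast names solid substrate for larch and solid substrate for ash, and puts double product in ash at 4.7% (3.5% to 6%), lower than this reckoning, holding that “the ratios of the intermediates depend little on reagent concentration”.

5. Larch ends with triple product largest at 33.7%, ahead of solid substrate at 29.2%. Ash ends with solid substrate largest at 37.1%, ahead of triple product at 27.2%. Double product ends at 4.99% in ash and 4.97% in larch.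

    starting material + reagent → first product (k = 2.20 M⁻¹ min⁻¹)
    reagent + first product → double product (k = 2.10 M⁻¹ min⁻¹)
    reagent + double product → triple product (k = 4.40 M⁻¹ min⁻¹)
    reagent + triple product ⇌ tetra adduct (K = 4.90 M⁻¹, k = 0.780 M⁻¹ min⁻¹)
    solid substrate ⇌ starting material, rate k5*(cs5 - [starting material]) while solid is left; crystals form when [starting material] > cs5 (solubility = 43.0 mM, k = 0.380 min⁻¹)

Ash ends with first product at 12.0% and a ratio of 0.418, against the 0.455 carried from the runs. The neighbour flask is ash with 1.2 M of reagent, 4.80 equiv on the solid substrate. Its first product ends at 0.358%, so the relay ratio gives 0.163% of double product. Solid substrate there stands at 0% and starting material at 0.0580%, while tetra adduct holds 58.9%. The neighbour's double product ends higher than the relay ratio gives, at 0.274%, a ratio of 0.765.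

The runs are simulated with made-up constants, noise included.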